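Remark: ring locants used throughout are C1 (ring CH carrying the CH2O arm, whose carbon is C1'), C2 (CMe2), C3 (CH–O), C4 and C5 (CH2), C6 (carbon with the exocyclic methylene); read this way the SMILES is the cis (1S,3R) isomer.

## The problem

Compound 20 is the 7-O-ether of umbelliferone (19) with a monocyclic C10 alcohol. The coumarin can be bought, so the task is the six-membered carbocycle C1–C6 and the single C1'–O link to it. In the ring, C1 (CH carrying C1'), the quaternary C2 (gem-dimethyl), C3 (CH–OAc) and C6 (exocyclic methylene) are contiguous; only C4 and C5 are bare.

The two stereocentres, C1 (S) and C3 (R), are cis but separated by C2, so neither can steer the other by vicinal induction. A one-carbon acyl group on C1 can, however, reach C3 across C2 as a five-membered lactone that can only form cis. C1 can therefore control C3, and only C1 needs absolute control.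

The 1,1-disubstituted methylene moves into the ring under acid. C1–H is allylic and becomes acidic whenever C1' is a carbonyl carbon, so base at that stage threatens both the C1 configuration and the alkene position. The acetate and the coumarin lactone do not survive hydride, hydroxide or alkoxide and must come after the last reduction. C1' is a β-branched primary carbon, slow in substitution, and a free cis hydroxyl on C3 will close onto any activated C1' to give a bridged oxolane; this fixes the order of the last steps.

The feature that opens the ring to a cycloaddition is the array C6(=CH2)–C1(C1')–C2(Me2), with C3 and C4 free to be an alkene. C1, C6 and the methylene carbon are the footprint of an allenic carbonyl dienophile that has reacted at its conjugated double bond; C2–C5 are that of a diene ending in CMe2.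

## Retrosynthesis

**C1'–O ether bond.** The last bond cut is the alkyl–oxygen bond of the aryl ether, giving hydroxy acetate 18 and umbelliferone 19. Cutting the aryl–oxygen bond instead would need a 7-halocoumarin and a metal catalyst. Acetylating last would mean etherifying the free cis diol 15, whose activated C1' is captured by the C3 hydroxyl to form the bridged ether. The forward step must be a neutral substitution at a hindered primary carbon that spares acetate, lactone and methylene; a Mitsunobu reaction with the acidic phenol 19 fits. Compound 18 has lost the whole aromatic half.

**O–acetyl and O–silyl bonds.** 18 goes back through silyl ether acetate 17 and the primary silyl ether 16 to diol 15. No skeletal bond is cut. The detour is the price for placing the acetate on the hindered secondary oxygen while the more reactive primary one is kept for the ether. What is asked is a clean primary-over-secondary silylation, which the neopentyl-type environment of C3–OH makes easy.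

**C3–O bond.** Diol 15 is the reduction product of bridged γ-lactone 14. Lactone 14 comes from acid 12 by cutting the C3–O bond, via iodolactone 13, in which the C4–I bond is cut as well. Hydroboration or epoxidation of a C3=C4 alkene would have no regio- or facial control beside a quaternary carbon, and a C3 ketone would have to be made first. Delivery from the C1 carboxyl reaches C3 through a five-membered ring and only from the face of C1. The precursor has one stereocentre and one oxygen fewer. The forward reaction must choose C3=C4 over the methylene and C3 over C4.

**Acyl C–N bond.** Acid 12 is released from imide 10 (through percarboxylate 11). The oxazolidinone is in 10 only to give the catalyst a second binding point. The cleavage must not enolise C1.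

**C1–C2 and C5–C6 bonds (key cut).** Imide 10 is divided into allenoyl imide 8 and 4-methylpenta-1,3-diene 9. No other [4+2] partition of the ring puts the carbonyl-bearing C1 and the methylene-bearing C6 together in the dienophile, and this one delivers the methylene, the gem-dimethyl flank and the C3=C4 handle in one step. Both precursors are achiral and acyclic. The forward reaction must be periselective for [4+2] with a diene that is reluctant to be s-cis, regioselective (CMe2 to C1), site-selective for the conjugated allene bond and face-selective at C1.

**Cα=Cβ bond of the allene, then P–C and N–acyl bonds.** Imide 8 is cut at the double bond that becomes C1–C6, into ylide 6 and ketene 7. Both are generated in the flask from phosphonium salt 4 and acetyl chloride 5. Salt 4 comes from bromoacetyl imide 3, and 3 from oxazolidin-2-one 1 and bromoacetyl bromide 2. Acylating 1 with an activated buta-2,3-dienoic acid is shorter on paper but exposes an allenic acyl donor to amine base; the Wittig route builds the allene last under the conditions used for allenoates.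

## Roads not taken

**Alternative 1:** The ring is bought instead of built. The cut is at the C2–CH3 bond and the C1–C1' bond, leading back to the enone A2, (R)-4-[(tert-butyldimethylsilyl)oxy]-3-methylcyclohex-2-en-1-one. Forward, Me2CuLi would add to the β-carbon of A2 and the enolate would be trapped by monomeric formaldehyde to give β-hydroxy ketone A1; its ketone carbon is C6 of 20.

- Merits: no ring-forming step can fail; the C3 oxygen is present from the start with its configuration; the two oxygens are differentiated from the outset, which the chosen plan reaches only through steps 9 and 10. In these respects this road is better.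
- Weak points:
  - A2 is not a commodity as a single enantiomer and costs several steps.
  - Cuprate additions that create a quaternary carbon on a β,β-disubstituted enone are sluggish and usually need Me3SiCl, which captures the enolate and removes the one-pot aldol.
  - The C1 configuration rests on relay from C3 across C2 or on equilibration α to the ketone.
  - The methylene is still missing. A1 is a hindered β-hydroxy ketone that can dehydrate, undergo retro-aldol cleavage or epimerise under olefination conditions.
- Comparison: the overall length is similar once A2 and the protection around the olefination are counted. The hard step moves from ring formation to a late methylenation. Against the safer ring supply, the chosen plan sets a methylene that arrives with the ring and a C1 set by a catalyst from achiral materials.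

**Alternative 2:** The cut is the C1–C1' bond, with C1' delivered from the C3 oxygen. Forward, Me3SiOTf would ionise the methoxymethyl ether of ring allylsilane A4 to an oxocarbenium ion. Attack by the γ-carbon (C1) would form C1–C1', release silicon to create the C6 methylene, and close the bridged oxolane A3. Acylative opening to bromo acetate A5 and alkylation of 19 would finish.

- Merits: the tether guarantees the cis relation as the lactone does in the chosen plan; the allylsilane places the methylene without ambiguity; only two steps follow the key step, against seven here. In step count after the key step this road is clearly better.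
- Weak points:
  - A4 needs its C3 configuration and the ring allylsilane built in a separate multi-step sequence.
  - The cyclisation must pass through a conformer with the bulky alkoxy group axial beside CMe2.
  - The ending treats an acid-labile methylene with an acyl halide and Lewis acid, then asks a phenoxide to substitute a β-branched primary bromide.
- Comparison: the chosen plan sets against the short ending a one-step catalytic ring construction from commercial pieces and an ending under neutral conditions. It keeps the A3-to-A5 ending in reserve for step 6.

**Alternative 3:** The coumarin is built rather than bought. The cuts are C8–C8a, C6–C7, C4a–C8a and O1–C2. Forward, irradiation of the dienyl diazoketone A8 would give, by Wolff rearrangement, a dienylketene that adds to ynol ether A7. Cyclobutenone opening, 6π electrocyclisation, tautomerisation and lactonisation would then close ring A (benzene) and ring B (pyranone) to give the silyl analogue A6 of the target.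

- Merits: the C1'–O bond is made at the alkoxide stage, so no substitution at the hindered C1' is needed, and the late stage is neutral. On that point it is better than a Mitsunobu reaction.
- Weak points:
  - It solves what 19 already solves and leaves the real problem untouched: the carbocycle with both stereocentres must still come from another route.
  - A7 and A8 each cost extra steps, and desilylation and acetylation still follow.
  - A ketene and ultraviolet light meet an electron-rich 1,1-disubstituted alkene that can undergo [2+2] addition.
- Comparison: the chosen plan answers the one real advantage with a reserve that also avoids substitution at C1' (aryl–oxygen coupling, given under step 11).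

Key step: step 4

## Route

**Step 1**

Reactants: 1 oxazolidin-2-one; 2 bromoacetyl bromide

Product: 3 3-(2-bromoacetyl)oxazolidin-2-one

Conditions: n-BuLi (1.0 equiv), THF, −78 °C; then 2, −78 → 0 °C

Reagents that add atoms: none

Why: N-acylation of a lithiated carbamate nitrogen by an acyl bromide; the acyl carbon is far more electrophilic than the CH2Br carbon, so the bromomethyl group is kept for step 2.

**Step 2**

Reactants: 3 3-(2-bromoacetyl)oxazolidin-2-one

Product: 4 [2-oxo-2-(2-oxooxazolidin-3-yl)ethyl]triphenylphosphonium bromide

Conditions: PPh3, toluene, rt

Reagents that add atoms: triphenylphosphine, `c1ccc(cc1)P(c1ccccc1)c1ccccc1`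

Why: SN2 quaternisation of PPh3 by an α-bromo carbonyl compound, the usual first half of a Wittig reagent preparation; the salt should precipitate from toluene.

**Step 3**

Reactants: 4 [2-oxo-2-(2-oxooxazolidin-3-yl)ethyl]triphenylphosphonium bromide; 5 acetyl chloride

Product: 8 3-(buta-2,3-dienoyl)oxazolidin-2-one, via the phosphorus ylide 6 (not isolated), via ketene 7 (not isolated)

Conditions: Et3N (2.1 equiv), CH2Cl2, 0 °C; then 5 added slowly, 0 °C → rt

Reagents that add atoms: none

Why: Et3N deprotonates the acidic CH2 of 4 to the imide-stabilised ylide 6 and dehydrochlorinates 5 to ketene 7; Wittig olefination of the ketene carbonyl by 6 gives the allene and Ph3PO, the standard way to buta-2,3-dienoic acid derivatives. Slow addition keeps the ketene concentration low and limits C-acylation of the ylide.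

**Step 4**

Reactants: 8 3-(buta-2,3-dienoyl)oxazolidin-2-one; 9 4-methylpenta-1,3-diene

Product: 10 (S)-3-(2,2-dimethyl-6-methylenecyclohex-3-ene-1-carbonyl)oxazolidin-2-one

Conditions: Cu((S,S)-tBu-box)(SbF6)2 (10 mol %), 9 (5 equiv), CH2Cl2, 0 °C → rt

Reagents that add atoms: none

Why: Both carbonyl oxygens of 8 chelate the square-planar divalent copper centre of the complex (tBu-box = 2,2'-(propane-2,2-diyl)bis[(4S)-4-tert-butyl-4,5-dihydrooxazole]), which lowers the LUMO of the conjugated Cα=Cβ bond only, because the distal allene bond is orthogonal to the carbonyl π system. The reaction is a concerted but strongly asynchronous normal-demand [4+2] cycloaddition: the unsubstituted diene terminus (largest HOMO coefficient, future C5) bonds first to the central allene carbon (C6) and the CMe2 terminus then bonds to the α-carbon (C1), which puts CMe2 next to the carbonyl-bearing carbon. The closest known reactions are Lewis-acid-catalysed Diels–Alder reactions of allenic esters at their conjugated double bond and copper bis(oxazoline)-catalysed Diels–Alder reactions of acryloyl oxazolidinones with acyclic 1-substituted dienes. The six-membered carbocycle is closed by intermolecular cycloaddition, both ring bonds (C1–C2 and C5–C6) being made in this step. The only new stereocentre, C1, is set by the ligand: in the s-cis chelate a tert-butyl group of the (S,S) ligand covers the Si face of the α-carbon, so the diene adds to the Re face and C1 is S, and the endo or exo orientation of the diene has no stereochemical consequence. The step needs periselectivity for [4+2] over stepwise four-ring closure because the cis methyl group of 9 makes the s-cis conformer scarce; the hexafluoroantimonate complex (the most Lewis acidic of its family), high concentration and an excess of the cheap diene are chosen for that reason. The untouched allene bond becomes the C6 methylene and the new ring alkene lies at C3=C4, where oxygen is needed next.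

**Step 5**

Reactants: 10 (S)-3-(2,2-dimethyl-6-methylenecyclohex-3-ene-1-carbonyl)oxazolidin-2-one

Product: 12 (S)-2,2-dimethyl-6-methylenecyclohex-3-ene-1-carboxylic acid, via the lithium percarboxylate 11 (not isolated)

Conditions: LiOH, H2O2, THF/H2O, 0 °C; then aqueous Na2SO3; then dilute HCl to pH 3

Reagents that add atoms: hydrogen peroxide, `OO`

Why: Hydroperoxide is more nucleophilic and less basic than hydroxide and cleaves hindered acyl oxazolidinones at the exocyclic carbonyl without enolising the α-carbon; sulfite reduces the percarboxylate 11 to the acid. C1 is not touched and the isolated alkenes are inert to alkaline H2O2.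

**Step 6**

Reactants: 12 (S)-2,2-dimethyl-6-methylenecyclohex-3-ene-1-carboxylic acid

Product: 13 (1S,4S,5S)-4-iodo-8,8-dimethyl-2-methylene-6-oxabicyclo[3.2.1]octan-7-one

Conditions: I2, KI, NaHCO3, THF/H2O, 0 °C, dark

Reagents that add atoms: iodine, `II`

Why: Iodolactonisation: reversible iodonium formation on the C3=C4 face anti to the carboxylate and 5-exo attack of the axial carboxylate at C3 give the bridged γ-lactone, which can only form cis, so the C3 oxygen is set cis to C1 and iodine ends trans on C4. The methylene is β,γ to the acid and could close only a four-membered lactone, which is slower and reversible; closure at C4 would need a six-membered bridge through a boat.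

**Step 7**

Reactants: 13 (1S,4S,5S)-4-iodo-8,8-dimethyl-2-methylene-6-oxabicyclo[3.2.1]octan-7-one

Product: 14 (1S,5R)-8,8-dimethyl-2-methylene-6-oxabicyclo[3.2.1]octan-7-one

Conditions: Bu3SnH, AIBN (cat.), toluene, 80 °C

Reagents that add atoms: none

Why: Radical chain dehalogenation; the secondary C4 radical takes hydrogen from Bu3SnH faster than it rearranges, and the neutral conditions leave the lactone, C1 and the methylene alone. The oxygen-bearing carbon changes its descriptor from S to R only because iodine no longer ranks its neighbour first.

**Step 8**

Reactants: 14 (1S,5R)-8,8-dimethyl-2-methylene-6-oxabicyclo[3.2.1]octan-7-one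

Product: 15 (1R,3S)-3-(hydroxymethyl)-2,2-dimethyl-4-methylenecyclohexan-1-ol

Conditions: LiAlH4, THF, 0 °C → rt

Reagents that add atoms: none

Why: Hydride reduction of a lactone to a diol; hydride addition to the carbonyl is faster than enolisation and no bond at C1 or C3 is broken, so both stereocentres are kept.

**Step 9**

Reactants: 15 (1R,3S)-3-(hydroxymethyl)-2,2-dimethyl-4-methylenecyclohexan-1-ol

Product: 17 (1R,3S)-3-{[(tert-butyldimethylsilyl)oxy]methyl}-2,2-dimethyl-4-methylenecyclohexyl acetate, via the primary silyl ether 16 (not isolated)

Conditions: TBSCl (1.05 equiv), imidazole, CH2Cl2, 0 °C; then Ac2O, Et3N, DMAP (cat.), rt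

Reagents that add atoms: tert-butyldimethylsilyl chloride, `CC(C)(C)[Si](C)(C)Cl`; acetic anhydride, `CC(=O)OC(C)=O`

Why: The primary hydroxyl is silylated selectively because the secondary one is neopentyl-type; DMAP-catalysed acetylation then caps the C3 hydroxyl. The primary oxygen is masked first because a free cis C3 hydroxyl would close onto an activated C1' to give the bridged oxolane.

**Step 10**

Reactants: 17 (1R,3S)-3-{[(tert-butyldimethylsilyl)oxy]methyl}-2,2-dimethyl-4-methylenecyclohexyl acetate

Product: 18 (1R,3S)-3-(hydroxymethyl)-2,2-dimethyl-4-methylenecyclohexyl acetate

Conditions: HF·pyridine, pyridine, THF, 0 °C → rt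

Reagents that add atoms: none

Why: Fluoride cleavage of the Si–O bond under buffered, weakly acidic conditions, which should neither hydrolyse nor migrate the acetate nor move the methylene.

**Step 11**

Reactants: 18 (1R,3S)-3-(hydroxymethyl)-2,2-dimethyl-4-methylenecyclohexyl acetate; 19 umbelliferone

Product: 20 (1R,3S)-2,2-dimethyl-4-methylene-3-{[(2-oxo-2H-chromen-7-yl)oxy]methyl}cyclohexyl acetate

Conditions: PPh3, DIAD, THF, 0 °C → rt

Reagents that add atoms: none

Why: Mitsunobu etherification: the acidic phenol 19 protonates the PPh3–DIAD betaine and its phenoxide displaces the alkoxyphosphonium group at the primary C1' in an SN2 step. No stereocentre is involved, and the neutral conditions spare the acetate, the coumarin lactone and the methylene.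

## Compound list

```
1 | oxazolidin-2-one | O=C1NCCO1 | starting material
2 | bromoacetyl bromide | O=C(Br)CBr | starting material
3 | 3-(2-bromoacetyl)oxazolidin-2-one | O=C(CBr)N1CCOC1=O | intermediate
4 | [2-oxo-2-(2-oxooxazolidin-3-yl)ethyl]triphenylphosphonium bromide | O=C(C[P+](c1ccccc1)(c1ccccc1)c1ccccc1)N1CCOC1=O.[Br-] | intermediate
5 | acetyl chloride | CC(=O)Cl | starting material
6 | 3-[2-(triphenylphosphoranylidene)acetyl]oxazolidin-2-one | O=C(C=P(c1ccccc1)(c1ccccc1)c1ccccc1)N1CCOC1=O | intermediate
7 | ketene (ethenone) | C=C=O | intermediate
8 | 3-(buta-2,3-dienoyl)oxazolidin-2-one | C=C=CC(=O)N1CCOC1=O | intermediate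
9 | 4-methylpenta-1,3-diene | CC(C)=CC=C | starting material
10 | (S)-3-(2,2-dimethyl-6-methylenecyclohex-3-ene-1-carbonyl)oxazolidin-2-one | C=C1CC=CC(C)(C)[C@H]1C(=O)N1CCOC1=O | intermediate
11 | lithium (S)-2,2-dimethyl-6-methylenecyclohex-3-ene-1-carboperoxoate | C=C1CC=CC(C)(C)[C@H]1C(=O)O[O-].[Li+] | intermediate
12 | (S)-2,2-dimethyl-6-methylenecyclohex-3-ene-1-carboxylic acid | C=C1CC=CC(C)(C)[C@H]1C(=O)O | intermediate
13 | (1S,4S,5S)-4-iodo-8,8-dimethyl-2-methylene-6-oxabicyclo[3.2.1]octan-7-one | C=C1C[C@H](I)[C@H]2OC(=O)[C@@H]1C2(C)C | intermediate
14 | (1S,5R)-8,8-dimethyl-2-methylene-6-oxabicyclo[3.2.1]octan-7-one | C=C1CC[C@H]2OC(=O)[C@@H]1C2(C)C | intermediate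
15 | (1R,3S)-3-(hydroxymethyl)-2,2-dimethyl-4-methylenecyclohexan-1-ol | C=C1CC[C@@H](O)C(C)(C)[C@H]1CO | intermediate
16 | (1R,3S)-3-{[(tert-butyldimethylsilyl)oxy]methyl}-2,2-dimethyl-4-methylenecyclohexan-1-ol | C=C1CC[C@@H](O)C(C)(C)[C@H]1CO[Si](C)(C)C(C)(C)C | intermediate
17 | (1R,3S)-3-{[(tert-butyldimethylsilyl)oxy]methyl}-2,2-dimethyl-4-methylenecyclohexyl acetate | C=C1CC[C@@H](OC(C)=O)C(C)(C)[C@H]1CO[Si](C)(C)C(C)(C)C | intermediate
18 | (1R,3S)-3-(hydroxymethyl)-2,2-dimethyl-4-methylenecyclohexyl acetate | C=C1CC[C@@H](OC(C)=O)C(C)(C)[C@H]1CO | intermediate
19 | umbelliferone (7-hydroxy-2H-chromen-2-one) | O=c1ccc2ccc(O)cc2o1 | starting material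
20 | (1R,3S)-2,2-dimethyl-4-methylene-3-{[(2-oxo-2H-chromen-7-yl)oxy]methyl}cyclohexyl acetate (CNP0300702.1) | C=C1CC[C@@H](OC(C)=O)C(C)(C)[C@H]1COc1ccc2ccc(=O)oc2c1 | target
```

## Step count and least certain steps

Total: 11 steps. Longest linear sequence: 11 steps (1 → 3 → 4 → 8 → 10 → 12 → 13 → 14 → 15 → 17 → 18 → 20); compounds 2, 5, 9 and 19 are purchased and enter along the way.

**Step 4 (key step).**
- Most likely failure: the cycloaddition is too slow because the cis methyl group of 9 keeps the diene out of the s-cis conformer. After the first bond (C5–C6) has begun to form, closure at the nearer allyl terminus to a four-membered ring, or addition of more diene (cationic oligomerisation), can then take over.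
- Further risks: incomplete face discrimination at room temperature, and slow migration of the methylene into conjugation through enolisation of the copper-bound product.
- Fallback (sets out from 2, 5 and 9, returns at 12): replace catalyst control by a covalently bound auxiliary and a stoichiometric, stronger activator. Commercial (R)-4-benzyloxazolidin-2-one (`O=C1N[C@H](Cc2ccccc2)CO1`) would be taken through the sequence of steps 1–3. Acylation with 2 gives (R)-4-benzyl-3-(2-bromoacetyl)oxazolidin-2-one F1, PPh3 gives {2-[(R)-4-benzyl-2-oxooxazolidin-3-yl]-2-oxoethyl}triphenylphosphonium bromide F2, and Et3N with 5 gives (R)-4-benzyl-3-(buta-2,3-dienoyl)oxazolidin-2-one F3. With Me2AlCl (1.4 equiv, CH2Cl2, −78 °C) the cationic dimethylaluminium chelate is a much stronger dienophile than the copper complex, and the benzyl group covers the Si face of the α-carbon. Addition of 9 should then give (R)-4-benzyl-3-[(S)-2,2-dimethyl-6-methylenecyclohex-3-ene-1-carbonyl]oxazolidin-2-one F4. Its minor diastereomer can be removed by chromatography or crystallisation, and LiOH/H2O2 as in step 5 leads to 12.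

**Step 6.**
- Most likely failure: wrong chemoselection. Iodine engages the more electron-rich methylene, followed by four-membered lactone closure or iodohydrin formation. To a lesser extent, closure at C4 instead of C3 is possible because C3 is neopentyl-type.
- Fallback (sets out from 10, returns at 20, bypasses steps 5–11): use a hydroxyl instead of a carboxyl as the internal nucleophile, for which a four-membered closure is not competitive. LiBH4 (THF, MeOH, 0 °C) reduces 10 to [(1S)-2,2-dimethyl-6-methylenecyclohex-3-en-1-yl]methanol F5. I2/NaHCO3 in MeCN gives by 5-exo iodoetherification (1S,4S,5S)-4-iodo-8,8-dimethyl-2-methylene-6-oxabicyclo[3.2.1]octane F6. Bu3SnH/AIBN gives (1S,5R)-8,8-dimethyl-2-methylene-6-oxabicyclo[3.2.1]octane F7, the same compound as A3. AcBr with catalytic ZnBr2 (CH2Cl2, 0 °C) opens the ether by bromide attack at the primary C1' to (1R,3S)-3-(bromomethyl)-2,2-dimethyl-4-methylenecyclohexyl acetate F8. This bromide alkylates 19 (K2CO3, DMF, 60 °C) to 20. The reserve is shorter but is not the first choice, because it exposes the methylene to an acyl halide and asks for substitution at a hindered bromide.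

**Step 3.**
- Most likely failure: base-induced isomerisation of the allenoyl imide to the but-2-ynoyl imide, amine-triggered oligomerisation of the electrophilic allene, or C-acylation of the ylide without olefination.
- Fallback (sets out from 1, returns at 8): form the N–acyl bond with the allene already in place. Commercial ethyl buta-2,3-dienoate (`C=C=CC(=O)OCC`) is saponified (LiOH, THF/H2O, 0 °C) to buta-2,3-dienoic acid F9. This is converted with pivaloyl chloride and N-methylmorpholine (THF, −20 °C) into buta-2,3-dienoic pivalic anhydride F10, which is added at −78 °C to the lithium salt of 1 to give 8.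

**Step 5.**
- Most likely failure: attack at the hindered exocyclic carbonyl is slow, so opening of the oxazolidinone ring, or enolisation towards C1 with loss of configuration and migration of the methylene into conjugation, can compete.
- Fallback (sets out from 10, returns at 13): omit the hydrolysis and treat 10 itself with I2 in aqueous THF. As with γ,δ-unsaturated carboxamides, the acyl oxygen closes onto C3, and water then releases oxazolidin-2-one from the cationic intermediate. No base is involved and no new isolated compound is made.

**Step 11.**
- Most likely failure: displacement at the β-branched C1' is slow, so elimination towards the exocyclic diene or alkylation of the reduced azodicarboxylate can win.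
- Fallback (sets out from 18, returns at 20): make the aryl–oxygen bond instead of the alkyl–oxygen bond. Palladium-catalysed C–O cross-coupling of 18 with commercial 7-bromocoumarin (`O=c1ccc2ccc(Br)cc2o1`), using Pd2(dba)3, tBuBrettPhos and Cs2CO3 in toluene at 80 °C, leaves C1' untouched and makes no new isolated compound.

## Further compounds

```
F1 | step 4 | (R)-4-benzyl-3-(2-bromoacetyl)oxazolidin-2-one | O=C(CBr)N1[C@H](Cc2ccccc2)COC1=O
F2 | step 4 | {2-[(R)-4-benzyl-2-oxooxazolidin-3-yl]-2-oxoethyl}triphenylphosphonium bromide | O=C(C[P+](c1ccccc1)(c1ccccc1)c1ccccc1)N1[C@H](Cc2ccccc2)COC1=O.[Br-]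
F3 | step 4 | (R)-4-benzyl-3-(buta-2,3-dienoyl)oxazolidin-2-one | C=C=CC(=O)N1[C@H](Cc2ccccc2)COC1=O
F4 | step 4 | (R)-4-benzyl-3-[(S)-2,2-dimethyl-6-methylenecyclohex-3-ene-1-carbonyl]oxazolidin-2-one | C=C1CC=CC(C)(C)[C@H]1C(=O)N1[C@H](Cc2ccccc2)COC1=O
F5 | step 6 | [(1S)-2,2-dimethyl-6-methylenecyclohex-3-en-1-yl]methanol | C=C1CC=CC(C)(C)[C@H]1CO
F6 | step 6 | (1S,4S,5S)-4-iodo-8,8-dimethyl-2-methylene-6-oxabicyclo[3.2.1]octane | C=C1C[C@H](I)[C@H]2OC[C@@H]1C2(C)C
F7 | step 6 | (1S,5R)-8,8-dimethyl-2-methylene-6-oxabicyclo[3.2.1]octane | C=C1CC[C@H]2OC[C@@H]1C2(C)C
F8 | step 6 | (1R,3S)-3-(bromomethyl)-2,2-dimethyl-4-methylenecyclohexyl acetate | C=C1CC[C@@H](OC(C)=O)C(C)(C)[C@H]1CBr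
F9 | step 3 | buta-2,3-dienoic acid | C=C=CC(=O)O
F10 | step 3 | buta-2,3-dienoic pivalic anhydride | C=C=CC(=O)OC(=O)C(C)(C)C
F0 | step 5 | none | none
F0 | step 11 | none | none
A1 | alternative 1 | (2S,4R)-4-[(tert-butyldimethylsilyl)oxy]-2-(hydroxymethyl)-3,3-dimethylcyclohexan-1-one | O=C1CC[C@@H](O[Si](C)(C)C(C)(C)C)C(C)(C)[C@H]1CO
A2 | alternative 1 | (R)-4-[(tert-butyldimethylsilyl)oxy]-3-methylcyclohex-2-en-1-one | O=C1CC[C@@H](O[Si](C)(C)C(C)(C)C)C(C)=C1
A3 | alternative 2 | (1S,5R)-8,8-dimethyl-2-methylene-6-oxabicyclo[3.2.1]octane | C=C1CC[C@H]2OC[C@@H]1C2(C)C
A4 | alternative 2 | {[(4R)-4-(methoxymethoxy)-3,3-dimethylcyclohex-1-en-1-yl]methyl}trimethylsilane | COCO[C@@H]1CCC(C[Si](C)(C)C)=CC1(C)C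
A5 | alternative 2 | (1R,3S)-3-(bromomethyl)-2,2-dimethyl-4-methylenecyclohexyl acetate | C=C1CC[C@@H](OC(C)=O)C(C)(C)[C@H]1CBr
A6 | alternative 3 | 7-{[(1S,3R)-3-[(tert-butyldimethylsilyl)oxy]-2,2-dimethyl-6-methylenecyclohexyl]methoxy}-2H-chromen-2-one | C=C1CC[C@@H](O[Si](C)(C)C(C)(C)C)C(C)(C)[C@H]1COc1ccc2ccc(=O)oc2c1
A7 | alternative 3 | tert-butyl{[(1R,3S)-3-[(ethynyloxy)methyl]-2,2-dimethyl-4-methylenecyclohexyl]oxy}dimethylsilane | C=C1CC[C@@H](O[Si](C)(C)C(C)(C)C)C(C)(C)[C@H]1COC#C
A8 | alternative 3 | methyl (2Z,4E)-7-diazo-6-oxohepta-2,4-dienoate | COC(=O)/C=C\C=C\C(=O)C=[N+]=[N-]
```
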